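**Plan** (locants are those of the 12-oxabicyclo[9.1.0]dodecane core: C1/C11 epoxide, C2 ester carbinol, C3=C4 E-alkene, C5 quaternary carbon, C7=C8 alkene)

1. Retrosynthetic cuts, in order: the C2 ester and the silyl groups; the ring bond C2–C3, back to an acyclic ω-ynal; the C1–C11 epoxide back to a (Z)-alkene made by Still–Gennari olefination; C7=C8 by Wittig olefination; the C5–alkynyl bond by SN2' alkynylation of geranyl phosphate.
2. Enabling feature: the trans C3=C4 alkene lies between the quaternary C5 and the oxygenated C2 next to the cis-epoxide. This is the retron of a reductive coupling between a tert-alkyl acetylene and an α-methyl α,β-epoxy aldehyde. The epoxy aldehyde has no α-hydrogen, and the cis-epoxide plus the C7=C8 alkene (ring carbons cis) fold the chain for closure of the 11-membered ring.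
3. Forward order: geraniol supplies C5 and the side chain, a dioxolane-bearing stabilised phosphorus ylide supplies C8–C11 with the future CH2OH, and an α-methyl Still–Gennari phosphonate supplies C1, its methyl and C2. The chain is built linearly, the epoxide is installed, the 11-membered carbocycle is closed in the only ring-forming C–C step, and the ester is added last.
4. Stereochemistry: C5 from catalyst-controlled allylic substitution; C1/C11 from Sharpless epoxidation of the (Z)-allylic alcohol; C2 from the adjacent epoxide during ring closure; alkene geometries from the Wittig reaction, the Still–Gennari reaction and syn addition across the alkyne.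

Key step: step 14

Assumption: the chiral NHC–Cu catalyst of step 2 is taken as the enantiomer that gives the (S)-quaternary carbon from the (E)-phosphate; this sense must be confirmed on the substitution product, and the fallback for step 2 reaches the same compound by reactions of predictable stereochemical course.

**Step 1**
Reactants: 1 geraniol
Product: 2 geranyl diethyl phosphate
Conditions: ClP(O)(OEt)2, Et3N, DMAP (cat.), CH2Cl2, 0 °C to rt
Reagents that add atoms: diethyl chlorophosphate, CCOP(Cl)(=O)OCC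
Why: O-phosphorylation of a primary allylic alcohol under amine base with DMAP catalysis is standard, leaves the (E)-alkene untouched and installs the leaving group for SN2' substitution.

**Step 2**
Reactants: 2 geranyl diethyl phosphate; 3 ethynyltrimethylsilane
Product: 5 trimethyl[(3S)-3-ethenyl-3,7-dimethyloct-6-en-1-yn-1-yl]silane, via alkynylalane 4 (not isolated)
Conditions: 3, i-Bu2AlH, Et3N (5 mol%), hexanes, rt; then 2, CuCl2·2H2O (5 mol%), chiral sulfonate-bearing imidazolinium salt (NHC precursor, 5 mol%), THF, −15 °C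
Reagents that add atoms: none
Why: Copper-catalysed enantioselective allylic substitution of a trisubstituted allylic phosphate with an alkynylaluminium reagent under a chiral bidentate sulfonate–NHC ligand is SN2'-selective, so the alkynyl group is delivered to the disubstituted alkene carbon and the all-carbon quaternary centre (methyl, homoprenyl, vinyl, silylethynyl) is set by catalyst control of the alkene face.

**Step 3**
Reactants: 5 trimethyl[(3S)-3-ethenyl-3,7-dimethyloct-6-en-1-yn-1-yl]silane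
Product: 8 (3S)-3-ethynyl-3,7-dimethyloct-6-en-1-ol, via alkylborane 6 (not isolated), via silyl alcohol 7 (not isolated)
Conditions: 9-BBN, THF, 0 °C to rt; then NaOH, H2O2, MeOH/H2O, 0 °C to rt
Reagents that add atoms: hydrogen peroxide, OO
Why: Anti-Markovnikov hydroboration with 9-BBN should take the monosubstituted vinyl group in preference to the trisubstituted alkene and the hindered silylalkyne, and the alkaline peroxide/methanol work-up oxidises the C–B bond and cleaves the alkynyl C–Si bond without touching the quaternary centre.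

**Step 4**
Reactants: 8 (3S)-3-ethynyl-3,7-dimethyloct-6-en-1-ol
Product: 9 (3S)-3-ethynyl-3,7-dimethyloct-6-enal
Conditions: Dess–Martin periodinane, NaHCO3, CH2Cl2, 0 °C to rt
Reagents that add atoms: none
Why: Dess–Martin oxidation of a primary alcohol stops at the aldehyde and tolerates the alkyne and alkene; the stereocentre is quaternary and cannot epimerise.

**Step 5**
Reactants: 10 ethyl (triphenyl-λ5-phosphanylidene)acetate; 11 2-(2-bromoethyl)-1,3-dioxolane
Product: 13 ethyl 4-(1,3-dioxolan-2-yl)-2-(triphenyl-λ5-phosphanylidene)butanoate, via phosphonium bromide 12 (not isolated)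
Conditions: NaI (cat.), MeCN, reflux; then NaOH (aq), CH2Cl2, 0 °C
Reagents that add atoms: none
Why: C-alkylation of the stabilised ylide by the primary halide (Finkelstein activation) gives the phosphonium salt, which aqueous NaOH deprotonates to the α-substituted stabilised ylide; the dioxolane is inert to these conditions.

**Step 6**
Reactants: 9 (3S)-3-ethynyl-3,7-dimethyloct-6-enal; 13 ethyl 4-(1,3-dioxolan-2-yl)-2-(triphenyl-λ5-phosphanylidene)butanoate
Product: 14 ethyl (2E,5S)-2-[2-(1,3-dioxolan-2-yl)ethyl]-5-ethynyl-5,9-dimethyldeca-2,8-dienoate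
Conditions: toluene, 90 °C
Reagents that add atoms: none
Why: Wittig olefination with an α-substituted stabilised ylide is under thermodynamic control and should place the ester trans to the aldehyde-derived chain, which is the geometry of C7=C8 with the two ring carbons cis.

**Step 7**
Reactants: 14 ethyl (2E,5S)-2-[2-(1,3-dioxolan-2-yl)ethyl]-5-ethynyl-5,9-dimethyldeca-2,8-dienoate
Product: 15 (2E,5S)-2-[2-(1,3-dioxolan-2-yl)ethyl]-5-ethynyl-5,9-dimethyldeca-2,8-dien-1-ol
Conditions: i-Bu2AlH, CH2Cl2, −78 °C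
Reagents that add atoms: none
Why: i-Bu2AlH reduces the conjugated ester 1,2 to the allylic alcohol at low temperature without affecting the acetal, the alkyne or the alkene geometry.

**Step 8**
Reactants: 15 (2E,5S)-2-[2-(1,3-dioxolan-2-yl)ethyl]-5-ethynyl-5,9-dimethyldeca-2,8-dien-1-ol
Product: 16 tert-butyl{[(2E,5S)-2-[2-(1,3-dioxolan-2-yl)ethyl]-5-ethynyl-5,9-dimethyldeca-2,8-dien-1-yl]oxy}diphenylsilane
Conditions: TBDPSCl, imidazole, DMF, rt
Reagents that add atoms: tert-butyl(chloro)diphenylsilane, CC(C)(C)[Si](Cl)(c1ccccc1)c1ccccc1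
Why: Silylation of the primary allylic alcohol gives an acid-robust ether that masks this hydroxyl through the epoxidation, the ring closure and the later acylation.

**Step 9**
Reactants: 16 tert-butyl{[(2E,5S)-2-[2-(1,3-dioxolan-2-yl)ethyl]-5-ethynyl-5,9-dimethyldeca-2,8-dien-1-yl]oxy}diphenylsilane
Product: 17 (4E,7S)-4-{[tert-butyl(diphenyl)silyl]oxymethyl}-7-ethynyl-7,11-dimethyldodeca-4,10-dienal
Conditions: PPTS, acetone/H2O, reflux
Reagents that add atoms: water, O
Why: Mild acid-catalysed acetal hydrolysis frees the aldehyde while the TBDPS ether, the trisubstituted alkenes and the alkyne should survive the weakly acidic medium.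

**Step 10**
Reactants: 17 (4E,7S)-4-{[tert-butyl(diphenyl)silyl]oxymethyl}-7-ethynyl-7,11-dimethyldodeca-4,10-dienal; 18 ethyl 2-[bis(2,2,2-trifluoroethoxy)phosphoryl]propanoate
Product: 19 ethyl (2Z,6E,9S)-6-{[tert-butyl(diphenyl)silyl]oxymethyl}-9-ethynyl-2,9,13-trimethyltetradeca-2,6,12-trienoate
Conditions: KN(SiMe3)2, 18-crown-6, THF, −78 °C
Reagents that add atoms: none
Why: Still–Gennari olefination with the α-methyl bis(trifluoroethyl) phosphonate is kinetically Z-selective for unbranched aldehydes, which places the ester cis to the chain as the later cis-epoxide requires.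

**Step 11**
Reactants: 19 ethyl (2Z,6E,9S)-6-{[tert-butyl(diphenyl)silyl]oxymethyl}-9-ethynyl-2,9,13-trimethyltetradeca-2,6,12-trienoate
Product: 20 (2Z,6E,9S)-6-{[tert-butyl(diphenyl)silyl]oxymethyl}-9-ethynyl-2,9,13-trimethyltetradeca-2,6,12-trien-1-ol
Conditions: i-Bu2AlH, CH2Cl2, −78 °C
Reagents that add atoms: none
Why: 1,2-Reduction of the (Z)-enoate with i-Bu2AlH gives the (Z)-allylic alcohol without isomerisation, an ester being far more stable towards Z/E drift than the corresponding enal.

**Step 12**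
Reactants: 20 (2Z,6E,9S)-6-{[tert-butyl(diphenyl)silyl]oxymethyl}-9-ethynyl-2,9,13-trimethyltetradeca-2,6,12-trien-1-ol
Product: 21 [(2S,3R)-3-[(3E,6S)-3-{[tert-butyl(diphenyl)silyl]oxymethyl}-6-ethynyl-6,10-dimethylundeca-3,9-dien-1-yl]-2-methyloxiran-2-yl]methanol
Conditions: Ti(OiPr)4 (cat.), L-(+)-diisopropyl tartrate, t-BuOOH, 4 Å MS, CH2Cl2, −20 °C
Reagents that add atoms: tert-butyl hydroperoxide, CC(C)(C)OO
Why: Sharpless asymmetric epoxidation acts only on the alkene of the free allylic alcohol; the L-(+)-tartrate complex delivers oxygen to the face that gives the (2S,3R) epoxy alcohol, and the Z-alkene sets the cis relationship of the two ring carbons on the epoxide.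

**Step 13**
Reactants: 21 [(2S,3R)-3-[(3E,6S)-3-{[tert-butyl(diphenyl)silyl]oxymethyl}-6-ethynyl-6,10-dimethylundeca-3,9-dien-1-yl]-2-methyloxiran-2-yl]methanol
Product: 22 (2R,3R)-3-[(3E,6S)-3-{[tert-butyl(diphenyl)silyl]oxymethyl}-6-ethynyl-6,10-dimethylundeca-3,9-dien-1-yl]-2-methyloxirane-2-carbaldehyde
Conditions: Dess–Martin periodinane, NaHCO3, CH2Cl2, 0 °C
Reagents that add atoms: none
Why: Buffered Dess–Martin oxidation converts the epoxy alcohol into the epoxy aldehyde without opening the epoxide, and the α-carbon is fully substituted so its configuration cannot be lost.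

**Step 14**
Reactants: 22 (2R,3R)-3-[(3E,6S)-3-{[tert-butyl(diphenyl)silyl]oxymethyl}-6-ethynyl-6,10-dimethylundeca-3,9-dien-1-yl]-2-methyloxirane-2-carbaldehyde
Product: 23 tert-butyl{[(1R,2S,3E,5S,7E,11R)-1,5-dimethyl-5-(4-methylpent-3-en-1-yl)-2-[(triethylsilyl)oxy]-12-oxabicyclo[9.1.0]dodeca-3,7-dien-8-yl]methoxy}diphenylsilane
Conditions: Ni(cod)2 (25 mol%), IMes·HCl (25 mol%), KOtBu (25 mol%), Et3SiH (5 equiv), THF, rt, slow addition of 22 (final 0.005 M)
Reagents that add atoms: triethylsilane, CC[SiH](CC)CC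
Why: Zerovalent nickel bearing the small NHC binds the terminal alkyne and the aldehyde of 22 and couples them oxidatively to an oxanickelacyclopentene (new C2–C3 bond); σ-bond metathesis of its Ni–O bond with Et3SiH and C–H reductive elimination at C4 then release the silyl ether and return the catalyst. The closest known reaction type is the nickel/NHC/silane reductive macrocyclisation of ω-ynals with terminal alkynes to endocyclic (E)-allylic silyl ethers. The 11-membered carbocycle closes endo with respect to the alkyne (both alkyne carbons enter the ring) and 11-exo-trig with respect to the carbonyl. The C3=C4 alkene is E because carbon and hydrogen add syn across the alkyne, and the new C2 centre is controlled by the adjacent epoxide: in the Cornforth-type arrangement (epoxide C1–O anti to C=O) the alkyne approaches past the C1 methyl group, anti to C11 and its cis chain, which should give the (2S) configuration. Bond formation at the terminal alkyne carbon is secured by the quaternary propargylic C5 together with the small ligand. Cyclisation over oligomerisation is secured by slow addition at high dilution and by the two cis ring units (cis-epoxide, C7=C8) that fold the chain.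

**Step 15**
Reactants: 23 tert-butyl{[(1R,2S,3E,5S,7E,11R)-1,5-dimethyl-5-(4-methylpent-3-en-1-yl)-2-[(triethylsilyl)oxy]-12-oxabicyclo[9.1.0]dodeca-3,7-dien-8-yl]methoxy}diphenylsilane
Product: 24 (1S,2S,3E,5S,7E,11R)-8-{[tert-butyl(diphenyl)silyl]oxymethyl}-1,5-dimethyl-5-(4-methylpent-3-en-1-yl)-12-oxabicyclo[9.1.0]dodeca-3,7-dien-2-ol
Conditions: HF·pyridine, pyridine, THF, 0 °C
Reagents that add atoms: none
Why: Buffered HF·pyridine should cleave the secondary triethylsilyl ether much faster than the primary TBDPS ether and should leave the trisubstituted epoxide intact (the C1 descriptor changes only because the priority order changes).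

**Step 16**
Reactants: 24 (1S,2S,3E,5S,7E,11R)-8-{[tert-butyl(diphenyl)silyl]oxymethyl}-1,5-dimethyl-5-(4-methylpent-3-en-1-yl)-12-oxabicyclo[9.1.0]dodeca-3,7-dien-2-ol; 25 3-methylbut-2-enoyl chloride
Product: 26 (1R,2S,3E,5S,7E,11R)-8-{[tert-butyl(diphenyl)silyl]oxymethyl}-1,5-dimethyl-5-(4-methylpent-3-en-1-yl)-12-oxabicyclo[9.1.0]dodeca-3,7-dien-2-yl 3-methylbut-2-enoate
Conditions: pyridine, DMAP (cat.), CH2Cl2, 0 °C to rt
Reagents that add atoms: none
Why: DMAP-catalysed acylation of the only free hydroxyl with the acid chloride under a weak base (to avoid deconjugation of the acyl group through a vinylketene) gives the ester with retention at C2.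

**Step 17**
Reactants: 26 (1R,2S,3E,5S,7E,11R)-8-{[tert-butyl(diphenyl)silyl]oxymethyl}-1,5-dimethyl-5-(4-methylpent-3-en-1-yl)-12-oxabicyclo[9.1.0]dodeca-3,7-dien-2-yl 3-methylbut-2-enoate
Product: 27 (1R,2S,3E,5S,7E,11R)-8-(hydroxymethyl)-1,5-dimethyl-5-(4-methylpent-3-en-1-yl)-12-oxabicyclo[9.1.0]dodeca-3,7-dien-2-yl 3-methylbut-2-enoate
Conditions: Bu4NF, AcOH, THF, 0 °C to rt
Reagents that add atoms: none
Why: Acetic acid-buffered fluoride removes the TBDPS group from the primary allylic oxygen while the buffered medium should spare the ester and the epoxide.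

**Compound list**
1 | geraniol, (2E)-3,7-dimethylocta-2,6-dien-1-ol | CC(C)=CCC/C(C)=C/CO | starting material
2 | geranyl diethyl phosphate | CC(C)=CCC/C(C)=C/COP(=O)(OCC)OCC | intermediate
3 | ethynyltrimethylsilane | C#C[Si](C)(C)C | starting material
4 | diisobutyl[(trimethylsilyl)ethynyl]aluminium | CC(C)C[Al](CC(C)C)C#C[Si](C)(C)C | intermediate
5 | trimethyl[(3S)-3-ethenyl-3,7-dimethyloct-6-en-1-yn-1-yl]silane | CC(C)=CCC[C@](C=C)(C)C#C[Si](C)(C)C | intermediate
6 | 9-[(3R)-3,7-dimethyl-3-[(trimethylsilyl)ethynyl]oct-6-en-1-yl]-9-borabicyclo[3.3.1]nonane | CC(C)=CCC[C@](CCB1C2CCCC1CCC2)(C)C#C[Si](C)(C)C | intermediate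
7 | (3S)-3,7-dimethyl-3-[(trimethylsilyl)ethynyl]oct-6-en-1-ol | CC(C)=CCC[C@](CCO)(C)C#C[Si](C)(C)C | intermediate
8 | (3S)-3-ethynyl-3,7-dimethyloct-6-en-1-ol | CC(C)=CCC[C@](CCO)(C)C#C | intermediate
9 | (3S)-3-ethynyl-3,7-dimethyloct-6-enal | CC(C)=CCC[C@](CC=O)(C)C#C | intermediate
10 | ethyl (triphenyl-λ5-phosphanylidene)acetate | CCOC(=O)C=P(c1ccccc1)(c1ccccc1)c1ccccc1 | starting material
11 | 2-(2-bromoethyl)-1,3-dioxolane | BrCCC1OCCO1 | starting material
12 | [4-(1,3-dioxolan-2-yl)-1-ethoxy-1-oxobutan-2-yl]triphenylphosphonium bromide | CCOC(=O)C(CCC1OCCO1)[P+](c1ccccc1)(c1ccccc1)c1ccccc1.[Br-] | intermediate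
13 | ethyl 4-(1,3-dioxolan-2-yl)-2-(triphenyl-λ5-phosphanylidene)butanoate | CCOC(=O)C(CCC1OCCO1)=P(c1ccccc1)(c1ccccc1)c1ccccc1 | intermediate
14 | ethyl (2E,5S)-2-[2-(1,3-dioxolan-2-yl)ethyl]-5-ethynyl-5,9-dimethyldeca-2,8-dienoate | CC(C)=CCC[C@](C/C=C(\CCC1OCCO1)C(=O)OCC)(C)C#C | intermediate
15 | (2E,5S)-2-[2-(1,3-dioxolan-2-yl)ethyl]-5-ethynyl-5,9-dimethyldeca-2,8-dien-1-ol | CC(C)=CCC[C@](C/C=C(\CCC1OCCO1)CO)(C)C#C | intermediate
16 | tert-butyl{[(2E,5S)-2-[2-(1,3-dioxolan-2-yl)ethyl]-5-ethynyl-5,9-dimethyldeca-2,8-dien-1-yl]oxy}diphenylsilane | CC(C)=CCC[C@](C/C=C(\CCC1OCCO1)CO[Si](c1ccccc1)(c1ccccc1)C(C)(C)C)(C)C#C | intermediate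
17 | (4E,7S)-4-{[tert-butyl(diphenyl)silyl]oxymethyl}-7-ethynyl-7,11-dimethyldodeca-4,10-dienal | CC(C)=CCC[C@](C/C=C(\CCC=O)CO[Si](c1ccccc1)(c1ccccc1)C(C)(C)C)(C)C#C | intermediate
18 | ethyl 2-[bis(2,2,2-trifluoroethoxy)phosphoryl]propanoate | CCOC(=O)C(C)P(=O)(OCC(F)(F)F)OCC(F)(F)F | starting material
19 | ethyl (2Z,6E,9S)-6-{[tert-butyl(diphenyl)silyl]oxymethyl}-9-ethynyl-2,9,13-trimethyltetradeca-2,6,12-trienoate | CC(C)=CCC[C@](C/C=C(\CC/C=C(/C)C(=O)OCC)CO[Si](c1ccccc1)(c1ccccc1)C(C)(C)C)(C)C#C | intermediate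
20 | (2Z,6E,9S)-6-{[tert-butyl(diphenyl)silyl]oxymethyl}-9-ethynyl-2,9,13-trimethyltetradeca-2,6,12-trien-1-ol | CC(C)=CCC[C@](C/C=C(\CC/C=C(/C)CO)CO[Si](c1ccccc1)(c1ccccc1)C(C)(C)C)(C)C#C | intermediate
21 | [(2S,3R)-3-[(3E,6S)-3-{[tert-butyl(diphenyl)silyl]oxymethyl}-6-ethynyl-6,10-dimethylundeca-3,9-dien-1-yl]-2-methyloxiran-2-yl]methanol | CC(C)=CCC[C@](C/C=C(\CC[C@H]1O[C@@]1(C)CO)CO[Si](c1ccccc1)(c1ccccc1)C(C)(C)C)(C)C#C | intermediate
22 | (2R,3R)-3-[(3E,6S)-3-{[tert-butyl(diphenyl)silyl]oxymethyl}-6-ethynyl-6,10-dimethylundeca-3,9-dien-1-yl]-2-methyloxirane-2-carbaldehyde | CC(C)=CCC[C@](C/C=C(\CC[C@H]1O[C@@]1(C)C=O)CO[Si](c1ccccc1)(c1ccccc1)C(C)(C)C)(C)C#C | intermediate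
23 | tert-butyl{[(1R,2S,3E,5S,7E,11R)-1,5-dimethyl-5-(4-methylpent-3-en-1-yl)-2-[(triethylsilyl)oxy]-12-oxabicyclo[9.1.0]dodeca-3,7-dien-8-yl]methoxy}diphenylsilane | CC(C)=CCC[C@]1(C)/C=C/[C@H](O[Si](CC)(CC)CC)[C@]2(C)O[C@@H]2CC/C(CO[Si](c2ccccc2)(c2ccccc2)C(C)(C)C)=C\C1 | intermediate
24 | (1S,2S,3E,5S,7E,11R)-8-{[tert-butyl(diphenyl)silyl]oxymethyl}-1,5-dimethyl-5-(4-methylpent-3-en-1-yl)-12-oxabicyclo[9.1.0]dodeca-3,7-dien-2-ol | CC(C)=CCC[C@]1(C)/C=C/[C@H](O)[C@]2(C)O[C@@H]2CC/C(CO[Si](c2ccccc2)(c2ccccc2)C(C)(C)C)=C\C1 | intermediate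
25 | 3-methylbut-2-enoyl chloride | CC(C)=CC(Cl)=O | starting material
26 | (1R,2S,3E,5S,7E,11R)-8-{[tert-butyl(diphenyl)silyl]oxymethyl}-1,5-dimethyl-5-(4-methylpent-3-en-1-yl)-12-oxabicyclo[9.1.0]dodeca-3,7-dien-2-yl 3-methylbut-2-enoate | CC(C)=CCC[C@]1(C)/C=C/[C@H](OC(=O)C=C(C)C)[C@]2(C)O[C@@H]2CC/C(CO[Si](c2ccccc2)(c2ccccc2)C(C)(C)C)=C\C1 | intermediate
27 | (1R,2S,3E,5S,7E,11R)-8-(hydroxymethyl)-1,5-dimethyl-5-(4-methylpent-3-en-1-yl)-12-oxabicyclo[9.1.0]dodeca-3,7-dien-2-yl 3-methylbut-2-enoate | CC(C)=CCC[C@]1(C)/C=C/[C@H](OC(=O)C=C(C)C)[C@]2(C)O[C@@H]2CC/C(CO)=C\C1 | target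

**Totals**
Total step count: 17. Longest linear sequence: 16 steps (steps 1–4 and 6–17 from geraniol; step 5 is a one-step side branch).

**Steps most likely to fail**

1. Step 14. The ring closure may lose to intermolecular coupling (oligomers) or to hydrosilylation of the aldehyde before cyclisation, and ring strain in the transition state may force attack on the other aldehyde face. Fallback (sets out from 20, comes back at 24): 20 is treated with Cp2Zr(H)Cl (excess, the first equivalent being consumed by the hydroxyl) and then I2 to give the (E)-vinyl iodide alcohol F1. Sharpless epoxidation under the conditions of step 12 gives the epoxy alcohol F2. Dess–Martin oxidation gives the iodo epoxy aldehyde F3. An intramolecular Nozaki–Hiyama–Kishi reaction (CrCl2, NiCl2 cat., DMSO/THF, high dilution) should then give alcohol 24 directly; the (E) geometry of the C3=C4 alkene comes from the syn hydrozirconation and is carried into the ring because the alkenylchromium species adds with retention.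

2. Step 2. The allylic substitution may proceed with insufficient or opposite facial selectivity, or with partial SN2 substitution, for a substrate whose two alkene substituents are both alkyl. Fallback (sets out from 1, comes back at 5): Sharpless epoxidation of geraniol with D-(−)-diethyl tartrate, Ti(OiPr)4 and t-BuOOH gives the (2R,3R)-epoxy alcohol F4. Et2AlC≡CSiMe3 (from LiC≡CSiMe3 and Et2AlCl) opens the epoxide at the tertiary carbon with inversion to give the diol F5, which sets the quaternary centre by known rules. NaIO4 cleaves the diol to the α-quaternary aldehyde F6, and Wittig methylenation with Ph3P=CH2 gives 5.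

3. Step 6. The α-branched stabilised ylide may react sluggishly with the neopentyl-type aldehyde, or the alkene may form with eroded E/Z control. Fallback (sets out from 9, comes back at 14): a Morita–Baylis–Hillman reaction of 9 with ethyl acrylate (DABCO) gives the hydroxy acrylate F7 as a mixture at the carbinol carbon, and acetylation (Ac2O, DMAP) gives the allylic acetate F8. SN2' substitution with (1,3-dioxolan-2-yl)CH2MgBr and catalytic CuI (one extra equivalent for the alkyne C–H) should give 14 with the ester trans to the chain.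

**Further compounds**
F1 | step 14 | (2Z,6E,9S)-6-{[tert-butyl(diphenyl)silyl]oxymethyl}-9-[(E)-2-iodoethenyl]-2,9,13-trimethyltetradeca-2,6,12-trien-1-ol | CC(C)=CCC[C@](C/C=C(\CC/C=C(/C)CO)CO[Si](c1ccccc1)(c1ccccc1)C(C)(C)C)(C)/C=C/I
F2 | step 14 | [(2S,3R)-3-[(3E,6S)-3-{[tert-butyl(diphenyl)silyl]oxymethyl}-6-[(E)-2-iodoethenyl]-6,10-dimethylundeca-3,9-dien-1-yl]-2-methyloxiran-2-yl]methanol | CC(C)=CCC[C@](C/C=C(\CC[C@H]1O[C@@]1(C)CO)CO[Si](c1ccccc1)(c1ccccc1)C(C)(C)C)(C)/C=C/I
F3 | step 14 | (2R,3R)-3-[(3E,6S)-3-{[tert-butyl(diphenyl)silyl]oxymethyl}-6-[(E)-2-iodoethenyl]-6,10-dimethylundeca-3,9-dien-1-yl]-2-methyloxirane-2-carbaldehyde | CC(C)=CCC[C@](C/C=C(\CC[C@H]1O[C@@]1(C)C=O)CO[Si](c1ccccc1)(c1ccccc1)C(C)(C)C)(C)/C=C/I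
F4 | step 2 | [(2R,3R)-3-methyl-3-(4-methylpent-3-en-1-yl)oxiran-2-yl]methanol | OC[C@H]1O[C@]1(C)CCC=C(C)C
F5 | step 2 | (2S,3R)-3,7-dimethyl-3-[(trimethylsilyl)ethynyl]oct-6-ene-1,2-diol | OC[C@@H](O)[C@@](C)(C#C[Si](C)(C)C)CCC=C(C)C
F6 | step 2 | (2R)-2,6-dimethyl-2-[(trimethylsilyl)ethynyl]hept-5-enal | O=C[C@@](C)(C#C[Si](C)(C)C)CCC=C(C)C
F7 | step 6 | ethyl (5S)-5-ethynyl-3-hydroxy-5,9-dimethyl-2-methylidenedec-8-enoate (mixture at C3) | CC(C)=CCC[C@](CC(O)C(=C)C(=O)OCC)(C)C#C
F8 | step 6 | ethyl (5S)-3-acetoxy-5-ethynyl-5,9-dimethyl-2-methylidenedec-8-enoate (mixture at C3) | CC(C)=CCC[C@](CC(OC(C)=O)C(=C)C(=O)OCC)(C)C#C
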